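**Plan**
- The pyrrole N1–C2–C5 unit, with the acyl group on C2 and the one-carbon arm on C5, is read as a ketone-stabilised azomethine ylide; the unsubstituted C3–C4 edge is read as a two-carbon acetylene equivalent.
- Cuts, in order: CH2OH back to an aldehyde masked as a dimethyl acetal; ring bonds C2–C3 and C4–C5 (imine ylide plus (E)-1,2-bis(phenylsulfonyl)ethene); the C5=N imine bond (aminomethyl ketone plus 2,2-dimethoxyacetaldehyde); the CO–CH2N bond (fatty acid chloride plus methyl isocyanoacetate).
- Forward: the chain is joined first (acid chloride and isocyanoacetate to an oxazole, then the aminomethyl ketone salt, then the imine). The only ring closes in the [3+2] step as a pyrrolidine and is aromatised by loss of two sulfinates.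
- Acetal hydrolysis and aldehyde-selective reduction finish the synthesis.
- Stereochemistry: the target has no stereocentre; the four ring centres of the cycloadduct are transient and disappear on aromatisation, so nothing has to be controlled.

Key step: step 5

Remark: 16-methylheptadecanoic acid is taken as the commercially available single iso-acid, not the technical isomer mixture sold as isostearic acid.
Remark: 2,2-dimethoxyacetaldehyde is sold as a 60 % aqueous solution and is assumed to be extracted into CH2Cl2 and dried before use.

**Route**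

Step 1
Reactants: 1 16-methylheptadecanoic acid
Product: 2 16-methylheptadecanoyl chloride
Conditions: (COCl)2, DMF (cat.), CH2Cl2, 0 °C → rt; concentrated and used crude
Reagents that add atoms: oxalyl chloride, O=C(Cl)C(=O)Cl
Why: DMF-catalysed acyl chloride formation with oxalyl chloride is clean for saturated fatty acids and leaves only volatile by-products.

Step 2
Reactants: 2 16-methylheptadecanoyl chloride; 3 methyl isocyanoacetate
Product: 5 methyl 5-(15-methylhexadecyl)-1,3-oxazole-4-carboxylate, via keto isocyanide 4 (not isolated)
Conditions: Et3N (3 equiv), DMAP (cat.), THF, 0 °C → rt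
Reagents that add atoms: none
Why: The deprotonated isocyanoacetate is C-acylated to 4, whose enolate oxygen closes onto the isocyanide carbon to give the aromatic oxazole (isocyanoacetate acylation–cyclisation, a formal [3+2] oxazole synthesis).

Step 3
Reactants: 5 methyl 5-(15-methylhexadecyl)-1,3-oxazole-4-carboxylate
Product: 7 1-amino-17-methyloctadecan-2-one hydrochloride, via amino keto ester hydrochloride 6 (not isolated)
Conditions: 6 M HCl, 1,4-dioxane, reflux
Reagents that add atoms: hydrogen chloride, Cl
Why: Hot aqueous acid opens the oxazole and releases its C2 as formic acid to give 6, then ester hydrolysis and decarboxylation leave the aminomethyl ketone, which stays protonated and so cannot self-condense (acid hydrolysis of 5-alkyloxazole-4-carboxylates).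

Step 4
Reactants: 7 1-amino-17-methyloctadecan-2-one hydrochloride; 8 2,2-dimethoxyacetaldehyde
Product: 9 (E)-1-[(2,2-dimethoxyethylidene)amino]-17-methyloctadecan-2-one
Conditions: Et3N (1 equiv, slow addition), 4 Å MS, CH2Cl2, 0 °C → rt; crude used directly
Reagents that add atoms: none
Why: Imine formation between a primary amine and a non-enolisable aldehyde is driven by the sieves, and slow release of the amine in the presence of excess aldehyde should trap it as the E-aldimine before it can dimerise to a dihydropyrazine.

Step 5
Reactants: 9 (E)-1-[(2,2-dimethoxyethylidene)amino]-17-methyloctadecan-2-one; 10 (E)-1,2-bis(phenylsulfonyl)ethene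
Product: 11 1-[5-(dimethoxymethyl)-3,4-bis(phenylsulfonyl)pyrrolidin-2-yl]-16-methylheptadecan-1-one (racemic diastereomer mixture)
Conditions: AgOAc (10 mol %), PPh3 (10 mol %), Et3N (20 mol %), THF, 0 °C → rt, dark
Reagents that add atoms: none
Why: AgOAc (monovalent silver) binds the imine nitrogen and ketone oxygen of 9, so catalytic Et3N can remove a proton from the CH2 between them to give an N,O-chelated silver azomethine ylide, which adds across the doubly activated alkene 10 in a 1,3-dipolar cycloaddition, best viewed as Michael addition of the ylide carbon followed by Mannich closure of the sulfonyl carbanion onto the metal-bound imine. The closest known reaction type is the silver- or copper-catalysed cycloaddition of α-imino ester ylides with 1,2-bis(sulfonyl)ethenes used as acetylene equivalents. The pyrrolidine is the only ring formed; it closes by an intermolecular [3+2] annulation that makes C2–C3 and C4–C5, the second bond in a formal 5-endo-trig Mannich step. Four stereocentres arise: the W-shaped chelated ylide should set C2 and C5 cis, the E geometry of 10 sets C3 and C4 trans, the endo/exo sense is left open and the product is racemic, none of which matters because step 6 removes every one of them. No regiocontrol is needed because 10 is symmetric; what is needed is ylide formation in preference to 1,3-proton shift or aza-Michael addition, and this is secured by the acidity of the keto-flanked CH2, by the non-enolisable acetal-bearing imine carbon and by the absence of free amine in the preformed imine.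

Step 6
Reactants: 11 1-[5-(dimethoxymethyl)-3,4-bis(phenylsulfonyl)pyrrolidin-2-yl]-16-methylheptadecan-1-one
Product: 13 1-[5-(dimethoxymethyl)-1H-pyrrol-2-yl]-16-methylheptadecan-1-one, via sulfonyl dihydropyrrole 12 (not isolated)
Conditions: DBU (3 equiv), THF, rt → 50 °C
Reagents that add atoms: none
Why: DBU removes the acidic C2–H next to the ketone and expels the C3 sulfinate (E1cB) to give enaminone 12, whose enamine nitrogen then pushes out the C4 sulfinate vinylogously, and proton loss from C5 gives the aromatic pyrrole without any oxidant (base-induced double sulfinate elimination from 3,4-bis(sulfonyl)pyrrolidines).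

Step 7
Reactants: 13 1-[5-(dimethoxymethyl)-1H-pyrrol-2-yl]-16-methylheptadecan-1-one
Product: 14 5-(16-methylheptadecanoyl)-1H-pyrrole-2-carbaldehyde
Conditions: 1 M HCl, THF, rt
Reagents that add atoms: water, O
Why: Acid-catalysed hydrolysis of a dimethyl acetal is easy at a pyrrolyl carbon, while the electron-poor acylpyrrole tolerates dilute acid and the ketone is untouched.

Step 8
Reactants: 14 5-(16-methylheptadecanoyl)-1H-pyrrole-2-carbaldehyde
Product: 15 1-[5-(hydroxymethyl)-1H-pyrrol-2-yl]-16-methylheptadecan-1-one
Conditions: NaBH4 (0.5 equiv), THF/MeOH, −20 °C; pH 7 phosphate buffer quench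
Reagents that add atoms: none
Why: In this chemoselective borohydride reduction the aldehyde should react much faster at low temperature than the more hindered, less electrophilic pyrrolyl alkyl ketone, and the buffered work-up keeps the hydroxymethylpyrrole from ionising to an azafulvene.

**Compound list**

1 | 16-methylheptadecanoic acid | CC(C)CCCCCCCCCCCCCCC(=O)O | starting material
2 | 16-methylheptadecanoyl chloride | CC(C)CCCCCCCCCCCCCCC(=O)Cl | intermediate
3 | methyl isocyanoacetate | COC(=O)C[N+]#[C-] | starting material
4 | methyl 2-isocyano-18-methyl-3-oxononadecanoate (racemic; not isolated) | CC(C)CCCCCCCCCCCCCCC(=O)C([N+]#[C-])C(=O)OC | intermediate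
5 | methyl 5-(15-methylhexadecyl)-1,3-oxazole-4-carboxylate | CC(C)CCCCCCCCCCCCCCc1ocnc1C(=O)OC | intermediate
6 | methyl 2-amino-18-methyl-3-oxononadecanoate hydrochloride (racemic; not isolated) | CC(C)CCCCCCCCCCCCCCC(=O)C(N)C(=O)OC.Cl | intermediate
7 | 1-amino-17-methyloctadecan-2-one hydrochloride | CC(C)CCCCCCCCCCCCCCC(=O)CN.Cl | intermediate
8 | 2,2-dimethoxyacetaldehyde | COC(OC)C=O | starting material
9 | (E)-1-[(2,2-dimethoxyethylidene)amino]-17-methyloctadecan-2-one | CC(C)CCCCCCCCCCCCCCC(=O)C/N=C/C(OC)OC | intermediate
10 | (E)-1,2-bis(phenylsulfonyl)ethene | O=S(=O)(/C=C/S(=O)(=O)c1ccccc1)c1ccccc1 | starting material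
11 | 1-[5-(dimethoxymethyl)-3,4-bis(phenylsulfonyl)pyrrolidin-2-yl]-16-methylheptadecan-1-one (racemic diastereomer mixture, 2,5-cis and 3,4-trans expected; configuration left unspecified because all four centres are erased in step 6) | CC(C)CCCCCCCCCCCCCCC(=O)C1NC(C(OC)OC)C(S(=O)(=O)c2ccccc2)C1S(=O)(=O)c1ccccc1 | intermediate
12 | 1-[5-(dimethoxymethyl)-4-(phenylsulfonyl)-4,5-dihydro-1H-pyrrol-2-yl]-16-methylheptadecan-1-one (racemic, relative configuration open; not isolated) | CC(C)CCCCCCCCCCCCCCC(=O)C1=CC(S(=O)(=O)c2ccccc2)C(C(OC)OC)N1 | intermediate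
13 | 1-[5-(dimethoxymethyl)-1H-pyrrol-2-yl]-16-methylheptadecan-1-one | CC(C)CCCCCCCCCCCCCCC(=O)c1ccc(C(OC)OC)[nH]1 | intermediate
14 | 5-(16-methylheptadecanoyl)-1H-pyrrole-2-carbaldehyde | CC(C)CCCCCCCCCCCCCCC(=O)c1ccc(C=O)[nH]1 | intermediate
15 | 1-[5-(hydroxymethyl)-1H-pyrrol-2-yl]-16-methylheptadecan-1-one | CC(C)CCCCCCCCCCCCCCC(=O)c1ccc(CO)[nH]1 | target

Total step count: 8. Longest linear sequence: 8 steps (1 to 15).

**Steps most likely to fail**

Step 5. The deprotonated imine may drift by 1,3-proton shift to its conjugated 2-aza-diene isomer, or be hydrolysed back to the aminoketone, faster than it is captured by the alkene, so that the ring never closes.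
- The fallback gives up the cycloaddition and makes the same aldehyde by C-acylation of a masked 5-metallated pyrrole-2-carbaldehyde. It sets out from acid chloride 2 and returns to the route at aldehyde 14.
- Acid chloride 2 is treated with MeNH(OMe)·HCl and pyridine in CH2Cl2 to give N-methoxy-N,16-dimethylheptadecanamide F1.
- Commercial pyrrole-2-carbaldehyde is condensed with aqueous dimethylamine to the azafulvene dimer 5,10-bis(dimethylamino)-5H,10H-dipyrrolo[1,2-a:1',2'-d]pyrazine F2, which blocks the nitrogen and masks the aldehyde at the same time.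
- Double lithiation of F2 with t-BuLi (THF, −15 °C) should take place at the free pyrrole α-carbon of each half. Addition of F1 (Weinreb ketone synthesis) and aqueous quench should then give 1,1'-[5,10-bis(dimethylamino)-5H,10H-dipyrrolo[1,2-a:1',2'-d]pyrazine-3,8-diyl]bis(16-methylheptadecan-1-one) F3.
- Hydrolysis with aqueous NaOAc at reflux unmasks both aldehyde groups and delivers two molecules of 14, which goes on to step 8.

Step 4. Once freed from its salt, the aminomethyl ketone may condense with itself to a dihydropyrazine faster than with the aldehyde, so that the imine is formed impurely or not at all.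
- The fallback makes the imine by a Staudinger/aza-Wittig sequence in which no free amine exists at any stage. It sets out from acid chloride 2 and returns at imine 9.
- Acid chloride 2 with Me3SiCHN2 (THF/MeCN, 0 °C) should give 1-diazo-17-methyloctadecan-2-one F4.
- Aqueous HBr converts it into 1-bromo-17-methyloctadecan-2-one F5, and NaN3 in DMF gives 1-azido-17-methyloctadecan-2-one F6.
- PPh3 is then added to a THF solution of F6 and aldehyde 8, so that the iminophosphorane 17-methyl-1-[(triphenylphosphoranylidene)amino]octadecan-2-one F7 is intercepted by the aldehyde as it forms. This gives 9, and the accompanying Ph3PO should be tolerated in step 5.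

Step 8. Hydride may also add to the ketone, or the hydroxymethyl product may ionise to an azafulvene that is reduced further or oligomerises, so that over-reduction or decomposition erodes the product.
- The fallback carries the one-carbon arm at the alcohol oxidation level from the start, so that no hydride step is needed. It sets out from aminoketone salt 7 and returns at target 15.
- Salt 7 is condensed as in step 4 with commercial (tert-butyldimethylsilyloxy)acetaldehyde to (E)-1-{[2-(tert-butyldimethylsilyloxy)ethylidene]amino}-17-methyloctadecan-2-one F8.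
- Cycloaddition with 10 under the conditions of step 5 should give 1-[5-(tert-butyldimethylsilyloxymethyl)-3,4-bis(phenylsulfonyl)pyrrolidin-2-yl]-16-methylheptadecan-1-one F9.
- DBU then leads through 1-[5-(tert-butyldimethylsilyloxymethyl)-4-(phenylsulfonyl)-4,5-dihydro-1H-pyrrol-2-yl]-16-methylheptadecan-1-one F10 to 1-[5-(tert-butyldimethylsilyloxymethyl)-1H-pyrrol-2-yl]-16-methylheptadecan-1-one F11.
- Bu4NF in THF removes the silyl group to give 15.

Further compounds
F1 | step 5 | N-methoxy-N,16-dimethylheptadecanamide | CC(C)CCCCCCCCCCCCCCC(=O)N(C)OC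
F2 | step 5 | 5,10-bis(dimethylamino)-5H,10H-dipyrrolo[1,2-a:1',2'-d]pyrazine (stereoisomer mixture) | CN(C)C1c2cccn2C(N(C)C)c2cccn12
F3 | step 5 | 1,1'-[5,10-bis(dimethylamino)-5H,10H-dipyrrolo[1,2-a:1',2'-d]pyrazine-3,8-diyl]bis(16-methylheptadecan-1-one) (stereoisomer mixture) | CN(C)C1c2ccc(C(=O)CCCCCCCCCCCCCCC(C)C)n2C(N(C)C)c2ccc(C(=O)CCCCCCCCCCCCCCC(C)C)n12
F4 | step 4 | 1-diazo-17-methyloctadecan-2-one | CC(C)CCCCCCCCCCCCCCC(=O)C=[N+]=[N-]
F5 | step 4 | 1-bromo-17-methyloctadecan-2-one | CC(C)CCCCCCCCCCCCCCC(=O)CBr
F6 | step 4 | 1-azido-17-methyloctadecan-2-one | CC(C)CCCCCCCCCCCCCCC(=O)CN=[N+]=[N-]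
F7 | step 4 | 17-methyl-1-[(triphenylphosphoranylidene)amino]octadecan-2-one (not isolated) | CC(C)CCCCCCCCCCCCCCC(=O)CN=P(c1ccccc1)(c1ccccc1)c1ccccc1
F8 | step 8 | (E)-1-{[2-(tert-butyldimethylsilyloxy)ethylidene]amino}-17-methyloctadecan-2-one | CC(C)CCCCCCCCCCCCCCC(=O)C/N=C/CO[Si](C)(C)C(C)(C)C
F9 | step 8 | 1-[5-(tert-butyldimethylsilyloxymethyl)-3,4-bis(phenylsulfonyl)pyrrolidin-2-yl]-16-methylheptadecan-1-one (racemic diastereomer mixture) | CC(C)CCCCCCCCCCCCCCC(=O)C1NC(CO[Si](C)(C)C(C)(C)C)C(S(=O)(=O)c2ccccc2)C1S(=O)(=O)c1ccccc1
F10 | step 8 | 1-[5-(tert-butyldimethylsilyloxymethyl)-4-(phenylsulfonyl)-4,5-dihydro-1H-pyrrol-2-yl]-16-methylheptadecan-1-one (racemic; not isolated) | CC(C)CCCCCCCCCCCCCCC(=O)C1=CC(S(=O)(=O)c2ccccc2)C(CO[Si](C)(C)C(C)(C)C)N1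
F11 | step 8 | 1-[5-(tert-butyldimethylsilyloxymethyl)-1H-pyrrol-2-yl]-16-methylheptadecan-1-one | CC(C)CCCCCCCCCCCCCCC(=O)c1ccc(CO[Si](C)(C)C(C)(C)C)[nH]1
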